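**Strategy.** Rings are lettered A to E from the 2,4,6-trioxygenated end, and position 1 of rings B to E carries the oxygen that comes from the previous ring. The hydroxyls at C4 and E4 lie para to the ether carbons C1 and E1, and C4 is also ortho to the ether carbon C5. Each is therefore carried as a formyl group, which first activates 2,4,6-trifluorobenzaldehyde for copper-free ether formation at C1, C5 and E1 and is then exchanged for oxygen. One double Baeyer–Villiger oxidation of precursor 16, the pentaaryl ether with formyl groups at C4 and E4 and eleven methyl ethers, forms the C4–O and E4–O bonds together; BBr3 then removes the methyl groups.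

Key step: step 10

Remark: the target has no stereocentre; in rings B and D the oxygen that leads on to the next ring sits on the carbon adjacent to position 1 and is called the outgoing oxygen below, whereas in ring C it sits on C5; compounds 1, 2, 6 and 8 and the building blocks F1, F2 and F6 of the fallbacks are assumed to be catalogue compounds.

Step 1
Reactants: 1 2,4,6-trimethoxyphenol; 2 2-fluoro-4,6-dimethoxybenzaldehyde
Product: 3 2,4-dimethoxy-6-(2,4,6-trimethoxyphenoxy)benzaldehyde (ring AB aldehyde)
Conditions: Cs2CO3, DMSO, 100 °C, Ar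
Reagents that add atoms: none
Why: Nucleophilic aromatic substitution (SNAr), in which the ortho formyl group stabilises the Meisenheimer adduct at the fluorine-bearing carbon and the electron-rich phenoxide of 1 should form the diaryl ether between rings A and B without copper.

Step 2
Reactants: 3 ring AB aldehyde
Product: 5 2,4-dimethoxy-6-(2,4,6-trimethoxyphenoxy)phenol (ring AB phenol), via aryl formate 4 (not isolated)
Conditions: mCPBA, NaHCO3, CH2Cl2, 0 °C to rt; aq. Na2S2O3; then K2CO3 (cat.), MeOH, rt, Ar
Reagents that add atoms: 3-chloroperbenzoic acid (mCPBA), OOC(=O)c1cccc(Cl)c1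
Why: Baeyer–Villiger (Dakin-type) oxidation of a 2,4,6-trioxygenated benzaldehyde, in which the electron-rich aryl group migrates in preference to hydride and methanolysis of the formate should free the outgoing hydroxyl of ring B.

Step 3
Reactants: 5 ring AB phenol; 6 2,4,6-trifluorobenzaldehyde
Product: 7 4-[2,4-dimethoxy-6-(2,4,6-trimethoxyphenoxy)phenoxy]-2,6-difluorobenzaldehyde (ring ABC difluoride)
Conditions: K2CO3, DMF, 0 °C to rt, Ar
Reagents that add atoms: none
Why: SNAr on a highly activated fluoroarene, in which the doubly ortho-substituted phenoxide of 5 in a dipolar aprotic solvent should attack the unhindered fluorine para to the formyl group and so form the ether from the outgoing oxygen of ring B to C1.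

Step 4
Reactants: 8 2,3,4-trimethoxyphenol
Product: 9 1,2,3-trimethoxy-4-(methoxymethoxy)benzene
Conditions: MOMCl, i-Pr2NEt, CH2Cl2, 0 °C to rt
Reagents that add atoms: chloromethyl methyl ether (MOMCl), COCCl
Why: Williamson-type O-alkylation of a phenol, which protects the future outgoing oxygen of ring D as an acetal that is stable to base and also serves as the directing group for the next step.

Step 5
Reactants: 9 1,2,3-trimethoxy-4-(methoxymethoxy)benzene
Product: 12 2-(methoxymethoxy)-3,4,5-trimethoxyphenol (ring D phenol; D1 hydroxyl free; outgoing oxygen as MOM ether), via aryllithium 10 (not isolated), via dimethyl arylboronate 11 (not isolated)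
Conditions: n-BuLi, THF, 0 °C; B(OMe)3, −78 °C to rt; then 30% aq. H2O2, aq. NaOH, 0 °C
Reagents that add atoms: hydrogen peroxide, OO
Why: Directed ortho-metalation followed by borylation and oxidation, in which the chelating methoxymethoxy group, a stronger director than methoxy, should steer lithiation to the adjacent free position and the C–B bond is then oxidised to the D1 hydroxyl.

Step 6
Reactants: 7 ring ABC difluoride; 12 ring D phenol
Product: 13 2-fluoro-6-[2-(methoxymethoxy)-3,4,5-trimethoxyphenoxy]-4-[2,4-dimethoxy-6-(2,4,6-trimethoxyphenoxy)phenoxy]benzaldehyde (ring ABCD fluoro aldehyde; MOM ether on ring D)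
Conditions: Cs2CO3, DMF, 60 °C, Ar
Reagents that add atoms: none
Why: SNAr at a fluorine ortho to the formyl group, in which the two fluorines of 7 are equivalent and the aryloxy group introduced first deactivates the ring, so that the reaction should stop after one displacement and give the D1–O–C5 ether.

Step 7
Reactants: 13 ring ABCD fluoro aldehyde
Product: 14 2-fluoro-6-(2-hydroxy-3,4,5-trimethoxyphenoxy)-4-[2,4-dimethoxy-6-(2,4,6-trimethoxyphenoxy)phenoxy]benzaldehyde (ring ABCD phenol; outgoing hydroxyl of ring D free)
Conditions: 3 M aq. HCl, THF, 45 °C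
Reagents that add atoms: none
Why: Acid-catalysed acetal hydrolysis of the aryl methoxymethyl ether, which should leave the aldehyde, the aryl fluoride and the diaryl and methyl ethers untouched.

Step 8
Reactants: 14 ring ABCD phenol; 6 2,4,6-trifluorobenzaldehyde
Product: 15 2-[2-(3,5-difluoro-4-formylphenoxy)-3,4,5-trimethoxyphenoxy]-6-fluoro-4-[2,4-dimethoxy-6-(2,4,6-trimethoxyphenoxy)phenoxy]benzaldehyde (pentaaryl ether trifluoro dialdehyde)
Conditions: K2CO3 added last to 14 and 6 (excess), DMF, 0 °C to rt, Ar
Reagents that add atoms: none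
Why: SNAr in which the hindered outgoing phenoxide of ring D should take the para fluorine of 6, by far the most electrophilic fluoroarene present, and so form the ether to E1 at a temperature low enough to keep the deactivated ring C fluorine and the ring C ether bond out of play.

Step 9
Reactants: 15 pentaaryl ether trifluoro dialdehyde
Product: 16 2-[2-(4-formyl-3,5-dimethoxyphenoxy)-3,4,5-trimethoxyphenoxy]-6-methoxy-4-[2,4-dimethoxy-6-(2,4,6-trimethoxyphenoxy)phenoxy]benzaldehyde (pentaaryl ether 4,4''-dialdehyde)
Conditions: NaOMe (excess), MeOH/THF, 60 °C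
Reagents that add atoms: sodium methoxide, [Na+].[O-]C
Why: Threefold SNAr by methoxide at the fluorines ortho to the two formyl groups (one on ring C, two on ring E), which should be selective because fluoride is displaced far faster than aryloxide from the same activated rings.

Step 10
Reactants: 16 pentaaryl ether 4,4''-dialdehyde
Product: 18 undeca-O-methyl pseudopentafuhalol D (C4-OH and E4-OH free), via bis(formate) 17 (not isolated)
Conditions: mCPBA (3 equiv), NaHCO3, CH2Cl2, 0 °C to rt; aq. Na2S2O3; then K2CO3 (cat.), MeOH, rt, Ar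
Reagents that add atoms: 3-chloroperbenzoic acid (mCPBA), OOC(=O)c1cccc(Cl)c1
Why: The peracid adds to each formyl carbon to give a Criegee-type peroxy hemiacetal, from which the aryl group migrates from carbon to oxygen with loss of 3-chlorobenzoate, and the resulting bis(aryl formate) 17 is opened to the two phenols by catalytic K2CO3 in methanol. The closest known reaction type is the Baeyer–Villiger (Dakin-type) oxidation of 2,6-dialkoxybenzaldehydes to phenols through their formates. No ring is closed and no stereocentre is formed, so no mode of closure and no stereocontrolling element is involved. The selectivity needed is aryl over hydride migration at both aldehydes, and it is secured by the two oxygens ortho to each formyl group and the para aryloxy oxygen (at C1 and at E1), which make each migrating carbon strongly electron-rich. Oxidation of the other polyalkoxy rings should be limited by the NaHCO3 buffer, the low temperature, the small excess of peracid and the destruction of that excess before the formates are opened, so that free phenols never meet the oxidant.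

Step 11
Reactants: 18 undeca-O-methyl pseudopentafuhalol D
Product: 19 pseudopentafuhalol D
Conditions: BBr3 (excess), CH2Cl2, −78 °C to rt; then H2O, Ar; Sephadex LH-20
Reagents that add atoms: none
Why: Lewis-acid-mediated cleavage of aryl methyl ethers, in which bromide attacks each boron-activated methyl group by SN2, while the four diaryl ether bonds offer no sp3 carbon and should persist.

**Compound list**

1 | 2,4,6-trimethoxyphenol | COc1cc(OC)c(O)c(OC)c1 | starting material
2 | 2-fluoro-4,6-dimethoxybenzaldehyde | COc1cc(F)c(C=O)c(OC)c1 | starting material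
3 | 2,4-dimethoxy-6-(2,4,6-trimethoxyphenoxy)benzaldehyde (ring AB aldehyde) | COc1cc(OC)c(Oc2cc(OC)cc(OC)c2C=O)c(OC)c1 | intermediate
4 | 2,4-dimethoxy-6-(2,4,6-trimethoxyphenoxy)phenyl formate (not isolated) | COc1cc(OC)c(Oc2cc(OC)cc(OC)c2OC=O)c(OC)c1 | intermediate
5 | 2,4-dimethoxy-6-(2,4,6-trimethoxyphenoxy)phenol (ring AB phenol) | COc1cc(OC)c(Oc2cc(OC)cc(OC)c2O)c(OC)c1 | intermediate
6 | 2,4,6-trifluorobenzaldehyde | O=Cc1c(F)cc(F)cc1F | starting material
7 | 4-[2,4-dimethoxy-6-(2,4,6-trimethoxyphenoxy)phenoxy]-2,6-difluorobenzaldehyde (ring ABC difluoride) | COc1cc(OC)c(Oc2cc(OC)cc(OC)c2Oc2cc(F)c(C=O)c(F)c2)c(OC)c1 | intermediate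
8 | 2,3,4-trimethoxyphenol | COc1ccc(O)c(OC)c1OC | starting material
9 | 1,2,3-trimethoxy-4-(methoxymethoxy)benzene | COCOc1ccc(OC)c(OC)c1OC | intermediate
10 | [2-(methoxymethoxy)-3,4,5-trimethoxyphenyl]lithium (not isolated) | [Li]c1cc(OC)c(OC)c(OC)c1OCOC | intermediate
11 | dimethyl [2-(methoxymethoxy)-3,4,5-trimethoxyphenyl]boronate (not isolated) | COB(OC)c1cc(OC)c(OC)c(OC)c1OCOC | intermediate
12 | 2-(methoxymethoxy)-3,4,5-trimethoxyphenol (ring D phenol) | COCOc1c(O)cc(OC)c(OC)c1OC | intermediate
13 | ring ABCD fluoro aldehyde with MOM ether on ring D | COc1cc(OC)c(Oc2cc(OC)cc(OC)c2Oc2cc(F)c(C=O)c(Oc3cc(OC)c(OC)c(OC)c3OCOC)c2)c(OC)c1 | intermediate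
14 | ring ABCD phenol with free outgoing hydroxyl on ring D | COc1cc(OC)c(Oc2cc(OC)cc(OC)c2Oc2cc(F)c(C=O)c(Oc3cc(OC)c(OC)c(OC)c3O)c2)c(OC)c1 | intermediate
15 | pentaaryl ether trifluoro dialdehyde (one F on ring C, two on ring E) | COc1cc(OC)c(Oc2cc(OC)cc(OC)c2Oc2cc(F)c(C=O)c(Oc3cc(OC)c(OC)c(OC)c3Oc3cc(F)c(C=O)c(F)c3)c2)c(OC)c1 | intermediate
16 | pentaaryl ether 4,4''-dialdehyde (formyl at C4 and E4, eleven OMe) | COc1cc(OC)c(Oc2cc(OC)cc(OC)c2Oc2cc(OC)c(C=O)c(Oc3cc(OC)c(OC)c(OC)c3Oc3cc(OC)c(C=O)c(OC)c3)c2)c(OC)c1 | intermediate
17 | bis(formate) at C4 and E4 (not isolated) | COc1cc(OC)c(Oc2cc(OC)cc(OC)c2Oc2cc(OC)c(OC=O)c(Oc3cc(OC)c(OC)c(OC)c3Oc3cc(OC)c(OC=O)c(OC)c3)c2)c(OC)c1 | intermediate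
18 | undeca-O-methyl pseudopentafuhalol D with free C4-OH and E4-OH | COc1cc(OC)c(Oc2cc(OC)cc(OC)c2Oc2cc(OC)c(O)c(Oc3cc(OC)c(OC)c(OC)c3Oc3cc(OC)c(O)c(OC)c3)c2)c(OC)c1 | intermediate
19 | pseudopentafuhalol D | Oc1cc(O)c(Oc2cc(O)cc(O)c2Oc2cc(O)c(O)c(Oc3cc(O)c(O)c(O)c3Oc3cc(O)c(O)c(O)c3)c2)c(O)c1 | target

**Total step count:** 11.
**Longest linear sequence:** 9 steps (steps 1, 2, 3, 6, 7, 8, 9, 10, 11).

**Steps most likely to fail**

Step 8. Three processes may interfere: attack at an ortho instead of the para fluorine of 6, slow reaction of the doubly ortho-substituted ring D phenoxide, and base-induced migration of ring C between the two adjacent oxygens of ring D through a spiro Meisenheimer adduct (Smiles-type). Fallback: setting out from 14, the bond from the outgoing oxygen of ring D to E1 is made by a Chan–Lam coupling mediated by Cu(OAc)2 (pyridine, 4 Å molecular sieves, CH2Cl2, air, rt) with (3,5-difluoro-4-formylphenyl)boronic acid F1. The boron atom fixes the point of attachment, and neither strong base nor heat is present to drive aryl migration. This oxidative coupling is known to accept phenols with two ortho substituents. Its product is 15, where the route is rejoined.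

Step 9. The last fluorides sit on donor-deactivated rings and may be displaced incompletely, while methoxide may attack the formyl-activated aryloxy carbons C1, C5 and E1 and cut ether bonds. Fallback: setting out from 5 and 12, the methoxy groups are brought in with the building blocks, so that no methoxide ever meets an aryl ether. Phenol 5 is joined (K2CO3, DMF, rt) to the para fluorine of 2,4-difluoro-6-methoxybenzaldehyde F2 to give the ring ABC monofluoride F3. Phenol 12 then displaces the remaining ortho fluorine of F3 (Cs2CO3, DMSO, 90 °C) to give the MOM-protected tetraaryl ether F4, and aqueous HCl in THF frees the ring D phenol F5. Finally F5 is coupled with 4-fluoro-2,6-dimethoxybenzaldehyde F6 (Cs2CO3, DMSO, 110 °C), whose only fluorine is para to the formyl group. This last coupling gives 16 directly, where the route is rejoined.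

Step 11. Cleavage of eleven ethers may stop short and give mixtures of partly methylated material, and the pyrogallol-type rings may oxidise in air during isolation. Fallback: setting out from 18, the crude BBr3 product is not isolated as the free polyphenol but acetylated at once (Ac2O, pyridine, DMAP cat.) to the tridecaacetate F7. F7 is stable to air and can be purified on silica, where under-demethylated material separates and can be returned to BBr3. Acid methanolysis of pure F7 (HCl generated from AcCl in MeOH, Ar, rt) and evaporation should then give 19.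

**Further compounds**

F1 | step 8 | (3,5-difluoro-4-formylphenyl)boronic acid | OB(O)c1cc(F)c(C=O)c(F)c1
F2 | step 9 | 2,4-difluoro-6-methoxybenzaldehyde | COc1cc(F)cc(F)c1C=O
F3 | step 9 | 4-[2,4-dimethoxy-6-(2,4,6-trimethoxyphenoxy)phenoxy]-2-fluoro-6-methoxybenzaldehyde | COc1cc(OC)c(Oc2cc(OC)cc(OC)c2Oc2cc(F)c(C=O)c(OC)c2)c(OC)c1
F4 | step 9 | 2-methoxy-6-[2-(methoxymethoxy)-3,4,5-trimethoxyphenoxy]-4-[2,4-dimethoxy-6-(2,4,6-trimethoxyphenoxy)phenoxy]benzaldehyde | COc1cc(OC)c(Oc2cc(OC)cc(OC)c2Oc2cc(OC)c(C=O)c(Oc3cc(OC)c(OC)c(OC)c3OCOC)c2)c(OC)c1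
F5 | step 9 | 2-(2-hydroxy-3,4,5-trimethoxyphenoxy)-6-methoxy-4-[2,4-dimethoxy-6-(2,4,6-trimethoxyphenoxy)phenoxy]benzaldehyde | COc1cc(OC)c(Oc2cc(OC)cc(OC)c2Oc2cc(OC)c(C=O)c(Oc3cc(OC)c(OC)c(OC)c3O)c2)c(OC)c1
F6 | step 9 | 4-fluoro-2,6-dimethoxybenzaldehyde | COc1cc(F)cc(OC)c1C=O
F7 | step 11 | pseudopentafuhalol D tridecaacetate | CC(=O)Oc1cc(OC(C)=O)c(Oc2cc(OC(C)=O)cc(OC(C)=O)c2Oc2cc(OC(C)=O)c(OC(C)=O)c(Oc3cc(OC(C)=O)c(OC(C)=O)c(OC(C)=O)c3Oc3cc(OC(C)=O)c(OC(C)=O)c(OC(C)=O)c3)c2)c(OC(C)=O)c1
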